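The benzene ring is cut across C5–C6. A squarate-derived 4-silyloxy-3-methoxy-2-methylcyclobutenone is heated; its carbinol carbon carries a buta-1,3-dien-2-yl group whose other inner carbon holds the silyl-protected (S)-carbinol and the prenyl chain. In one operation, 4π ring opening and 6π closure onto the inner vinyl group build the arene. The step exploits the ring's substitution pattern: para oxygens at C2 and C5 in different states, OMe at C3 next to Me at C4, and H at C6. The ketene oxygen becomes the free C5 phenol and the carbinol oxygen the silylated C2 oxygen, while the C7 methylidene and the C8 stereocentre pass through untouched.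

Key step: step 8

Numbering of the target used below: ring C1 (side chain), C2 (OH), C3 (OMe), C4 (Me), C5 (OAc), C6 (H); chain C7 (ring-bound alkene carbon, its CH2 is C14), C8 (carbinol, S), C9–C11 (prenyl).
Assumption: 19 is carried as the mixture of epimers at the ring carbinol carbon, because that carbon becomes sp2 in step 8.
Design remark: C8–O carries tert-butyldimethylsilyl and not a smaller silyl group, because a small silyl ether three atoms from a vinyllithium is prone to 1,4 O→C silyl migration; acid later removes this alkyl ether and leaves the aryl silyl ether in place.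

Step 1
Reactants: 1 dimethyl squarate
Product: 4 3-methoxy-4-methylcyclobut-3-ene-1,2-dione, via lithium alkoxide 2 (not isolated), via trifluoroacetate 3 (not isolated)
Conditions: MeLi, THF, −78 °C; TFAA, −78 °C; aq. NH4Cl
Reagents that add atoms: methyllithium [Li]C; water O
Why: 1,2-Addition of MeLi to one squarate carbonyl gives alkoxide 2, and O-trifluoroacetylation followed by aqueous work-up triggers allylic ionisation, attack of water at the methoxy-bearing carbon and loss of methanol, the standard conversion of a squarate ester into a 3-alkoxy-4-alkylcyclobutenedione.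

Step 2
Reactants: 5 1,4-dichlorobut-2-yne
Product: 7 2,3-bis(trimethylstannyl)buta-1,3-diene, via allenylmethyl chloride 6 (not isolated)
Conditions: Me6Sn2, MeLi, THF, −20 °C; 5, −78 °C → rt
Reagents that add atoms: hexamethylditin C[Sn](C)(C)[Sn](C)(C)C (delivered as trimethylstannyllithium [Li][Sn](C)(C)C)
Why: Two successive SN2' displacements by the stannyl anion, first at the alkyne to give allene 6 and then at the central allene carbon, place one tin on each inner carbon of a butadiene, a known entry to this 2,3-dimetallated diene.

Step 3
Reactants: 8 4-methylpent-3-enoic acid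
Product: 10 N-methoxy-N,4-dimethylpent-3-enamide, via acyl imidazole 9 (not isolated)
Conditions: CDI, CH2Cl2, 0 °C → rt; MeNHOMe·HCl, rt
Reagents that add atoms: N,O-dimethylhydroxylamine hydrochloride CNOC.Cl
Why: Amide coupling through the acyl imidazole runs without strong base, so the β,γ-double bond stays where it is and the Weinreb amide needed for a clean ketone synthesis is obtained.

Step 4
Reactants: 7 2,3-bis(trimethylstannyl)buta-1,3-diene; 10 N-methoxy-N,4-dimethylpent-3-enamide
Product: 13 7-methyl-3-methylidene-2-(trimethylstannyl)octa-1,6-dien-4-one, via stannyl dienyllithium 11 (not isolated), via tetrahedral adduct 12 (not isolated)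
Conditions: 7, MeLi (1.0 equiv), THF, −78 °C; 10, −78 °C; inverse quench into cold aq. NH4Cl; 13 taken on without storage
Reagents that add atoms: none
Why: Tin–lithium exchange with one equivalent of MeLi takes off a single stannyl group, and the resulting vinyllithium acylates the Weinreb amide only as far as the chelated adduct 12, which releases the enone on cold work-up (Weinreb ketone synthesis); the second tin is kept as the handle for step 7.

Step 5
Reactants: 13 7-methyl-3-methylidene-2-(trimethylstannyl)octa-1,6-dien-4-one
Product: 15 (4S)-7-methyl-3-methylidene-2-(trimethylstannyl)octa-1,6-dien-4-ol, via borate ester 14 (not isolated)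
Conditions: (R)-2-methyl-CBS-oxazaborolidine [(R)-1-methyl-3,3-diphenyltetrahydro-1H,3H-pyrrolo[1,2-c][1,3,2]oxazaborole] (0.2 equiv), catecholborane, toluene, −78 °C; MeOH, aq. work-up
Reagents that add atoms: none
Why: Corey–Bakshi–Shibata reduction: the ketone coordinates to the catalyst boron anti to its bulky α-branched dienyl group, which ranks as the large substituent against the prenyl CH2, so the (R)-catalyst delivers hydride to the face that gives the (S)-carbinol, the C8 stereocentre of the target, and catecholborane at −78 °C leaves the alkenes and the C–Sn bond alone.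

Step 6
Reactants: 15 (4S)-7-methyl-3-methylidene-2-(trimethylstannyl)octa-1,6-dien-4-ol
Product: 16 tert-butyldimethylsilyl ether of 15
Conditions: TBSOTf, 2,6-lutidine, CH2Cl2, −78 → 0 °C
Reagents that add atoms: tert-butyldimethylsilyl triflate CC(C)(C)[Si](C)(C)OS(=O)(=O)C(F)(F)F
Why: Silyl triflate silylation of a hindered secondary alcohol under lutidine buffering; tert-butyldimethylsilyl is chosen because it is too bulky to shift from oxygen to the neighbouring carbanion in step 7 at −78 °C.

Step 7
Reactants: 16 tert-butyldimethylsilyl ether of 15; 4 3-methoxy-4-methylcyclobut-3-ene-1,2-dione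
Product: 19 4-silyloxy-4-dienylcyclobutenone precursor (both epimers at the ring carbinol), via dienyllithium 17 (not isolated), via lithium alkoxide 18 (not isolated)
Conditions: 16, MeLi (0.95 equiv), THF, −78 °C; 4, −78 °C; TBSOTf, −78 → −40 °C; aq. NaHCO3
Reagents that add atoms: tert-butyldimethylsilyl triflate CC(C)(C)[Si](C)(C)OS(=O)(=O)C(F)(F)F
Why: Tin–lithium exchange gives the 2-lithiodiene, which adds 1,2 to the more electrophilic carbonyl of 4, the one next to the methoxy-bearing carbon and not the vinylogous ester carbonyl, and the tertiary lithium alkoxide is trapped cold by the silyl triflate before it can ring-open; the new ring carbinol centre is not controlled and need not be.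

Step 8
Reactants: 19 4-silyloxy-4-dienylcyclobutenone precursor
Product: 22 C5-hydroxy C2-silyloxy arene with the (S)-silyloxy side chain, via dienylketene 20 (not isolated), via cyclohexadienone 21 (not isolated)
Conditions: toluene (0.01 M, degassed), 110 °C
Reagents that add atoms: none
Why: Heat breaks the C1–C4 bond of the cyclobutenone in a conrotatory 4π electrocyclic ring opening to dienylketene 20, and a disrotatory 6π electrocyclisation of the unit made of the ketene C=C, the enol ether C=C and the inner vinyl group then joins the ketene carbon to the vinyl CH2 (C5–C6 of the target) to give cyclohexa-2,4-dienone 21, which enolises to phenol 22. The closest known reaction is the thermal ring expansion of squarate-derived 4-alkenyl-4-hydroxy- or 4-silyloxycyclobutenones to hydroquinones and their monoethers. The one ring formed, the benzene ring, is closed by this thermal 6π electrocyclisation followed by tautomerisation. No stereocentre is created: the ring carbinol carbon becomes sp2, so both epimers of 19 converge, and C8 lies outside the reacting π system and keeps its (S) configuration. The step needs torquoselectivity and periselectivity: the donor silyloxy group on the breaking bond rotates outward, which swings the butadienyl group inward beside the ketene, and only its inner vinyl group can reach the ketene carbon, so C6 ends as CH and the outer methylidene survives as C7=C14. High dilution guards the diene against intermolecular cycloaddition, and the regiochemistry (OMe beside the silylated C2 oxygen, Me beside the free C5 phenol) was already fixed by the site of addition in step 7.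

Step 9
Reactants: 22 C5-hydroxy C2-silyloxy arene with the (S)-silyloxy side chain
Product: 23 phenol–alcohol with the aryl silyl ether retained
Conditions: CSA (0.2 equiv), MeOH/CH2Cl2, 0 °C → rt
Reagents that add atoms: none
Why: Acid-catalysed methanolysis removes the alkyl silyl ether, while the aryl silyl ether, whose oxygen is far less basic, is inert to these conditions (selective silyl ether cleavage).

Step 10
Reactants: 23 phenol–alcohol with the aryl silyl ether retained
Product: 24 C5 aryl acetate with free C8 alcohol
Conditions: Ac2O (1.05 equiv), Et3N, CH2Cl2, −20 → 0 °C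
Reagents that add atoms: acetic anhydride CC(=O)OC(C)=O
Why: With triethylamine and no acyl-transfer catalyst the acidic C5 phenol is acetylated through its phenoxide much faster than the hindered secondary allylic alcohol, which gives chemoselective O-acetylation at the oxygen that came from the ketene carbonyl.

Step 11
Reactants: 24 C5 aryl acetate with free C8 alcohol; 25 angelic acid
Product: 27 C8 angelate with the aryl silyl ether retained, via mixed anhydride 26 (not isolated)
Conditions: 25, 2,4,6-trichlorobenzoyl chloride, Et3N, toluene, rt; 24, 75 °C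
Reagents that add atoms: none
Why: Yamaguchi-type esterification through the mixed anhydride: the alcohol attacks the unhindered angeloyl carbonyl, and the absence of nucleophilic catalysts such as DMAP avoids addition–elimination isomerisation of the (Z)-ester to the tiglate; C8 is not touched.

Step 12
Reactants: 27 C8 angelate with the aryl silyl ether retained
Product: 28 CNP0305991.1
Conditions: TBAF, AcOH (1:1), THF, 0 °C → rt
Reagents that add atoms: none
Why: Buffered fluoride cleaves the aryl silyl ether, the most fluoride-labile group present, and acetic acid protonates the phenoxide at once, so the aryl acetate and the allylic angelate are neither cleaved nor transferred.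

Compound list

1 | dimethyl squarate (3,4-dimethoxycyclobut-3-ene-1,2-dione) | COC1=C(OC)C(=O)C1=O | starting material
2 | lithium 2,3-dimethoxy-1-methyl-4-oxocyclobut-2-en-1-olate | [Li+].[O-]C1(C)C(OC)=C(OC)C1=O | intermediate (not isolated)
3 | 2,3-dimethoxy-1-methyl-4-oxocyclobut-2-en-1-yl trifluoroacetate | CC1(OC(=O)C(F)(F)F)C(OC)=C(OC)C1=O | intermediate (not isolated)
4 | 3-methoxy-4-methylcyclobut-3-ene-1,2-dione | COC1=C(C)C(=O)C1=O | intermediate
5 | 1,4-dichlorobut-2-yne | ClCC#CCCl | starting material
6 | (1-chlorobuta-2,3-dien-2-yl)trimethylstannane | ClCC(=C=C)[Sn](C)(C)C | intermediate (not isolated)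
7 | 2,3-bis(trimethylstannyl)buta-1,3-diene | C=C([Sn](C)(C)C)C(=C)[Sn](C)(C)C | intermediate
8 | 4-methylpent-3-enoic acid | CC(C)=CCC(=O)O | starting material
9 | 1-(4-methylpent-3-enoyl)imidazole | CC(C)=CCC(=O)n1ccnc1 | intermediate (not isolated)
10 | N-methoxy-N,4-dimethylpent-3-enamide | CC(C)=CCC(=O)N(C)OC | intermediate
11 | [3-(trimethylstannyl)buta-1,3-dien-2-yl]lithium | [Li]C(=C)C(=C)[Sn](C)(C)C | intermediate (not isolated)
12 | lithium 4-[methoxy(methyl)amino]-7-methyl-3-methylidene-2-(trimethylstannyl)octa-1,6-dien-4-olate | [Li+].[O-]C(CC=C(C)C)(N(C)OC)C(=C)C(=C)[Sn](C)(C)C | intermediate (not isolated)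
13 | 7-methyl-3-methylidene-2-(trimethylstannyl)octa-1,6-dien-4-one | C=C([Sn](C)(C)C)C(=C)C(=O)CC=C(C)C | intermediate
14 | 2-{[(4S)-7-methyl-3-methylidene-2-(trimethylstannyl)octa-1,6-dien-4-yl]oxy}-1,3,2-benzodioxaborole | C=C([Sn](C)(C)C)C(=C)[C@H](CC=C(C)C)OB1Oc2ccccc2O1 | intermediate (not isolated)
15 | (4S)-7-methyl-3-methylidene-2-(trimethylstannyl)octa-1,6-dien-4-ol | C=C([Sn](C)(C)C)C(=C)[C@H](CC=C(C)C)O | intermediate
16 | tert-butyldimethyl{[(4S)-7-methyl-3-methylidene-2-(trimethylstannyl)octa-1,6-dien-4-yl]oxy}silane | C=C([Sn](C)(C)C)C(=C)[C@H](CC=C(C)C)O[Si](C)(C)C(C)(C)C | intermediate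
17 | [(4S)-4-(tert-butyldimethylsilyloxy)-7-methyl-3-methylideneocta-1,6-dien-2-yl]lithium | [Li]C(=C)C(=C)[C@H](CC=C(C)C)O[Si](C)(C)C(C)(C)C | intermediate (not isolated)
18 | lithium alkoxide of the adduct of 17 with 4 (both epimers at the ring carbinol) | [Li+].[O-]C1(C(=C)C(=C)[C@H](CC=C(C)C)O[Si](C)(C)C(C)(C)C)C(OC)=C(C)C1=O | intermediate (not isolated)
19 | 4-(tert-butyldimethylsilyloxy)-4-[(4S)-4-(tert-butyldimethylsilyloxy)-7-methyl-3-methylideneocta-1,6-dien-2-yl]-3-methoxy-2-methylcyclobut-2-en-1-one (both epimers at ring C4) | O=C1C(C)=C(OC)C1(O[Si](C)(C)C(C)(C)C)C(=C)C(=C)[C@H](CC=C(C)C)O[Si](C)(C)C(C)(C)C | intermediate (key-step precursor)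
20 | (3Z)-4-(tert-butyldimethylsilyloxy)-4-[(4S)-4-(tert-butyldimethylsilyloxy)-7-methyl-3-methylideneocta-1,6-dien-2-yl]-3-methoxy-2-methylbuta-1,3-dien-1-one (dienyl group cis to the ketene) | O=C=C(C)/C(OC)=C(/O[Si](C)(C)C(C)(C)C)C(=C)C(=C)[C@H](CC=C(C)C)O[Si](C)(C)C(C)(C)C | intermediate (not isolated)
21 | 4-(tert-butyldimethylsilyloxy)-5-[(3S)-3-(tert-butyldimethylsilyloxy)-6-methylhepta-1,5-dien-2-yl]-3-methoxy-2-methylcyclohexa-2,4-dien-1-one | O=C1CC(C(=C)[C@H](CC=C(C)C)O[Si](C)(C)C(C)(C)C)=C(O[Si](C)(C)C(C)(C)C)C(OC)=C1C | intermediate (not isolated)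
22 | 4-(tert-butyldimethylsilyloxy)-5-[(3S)-3-(tert-butyldimethylsilyloxy)-6-methylhepta-1,5-dien-2-yl]-3-methoxy-2-methylphenol | C=C(c1cc(O)c(C)c(OC)c1O[Si](C)(C)C(C)(C)C)[C@H](CC=C(C)C)O[Si](C)(C)C(C)(C)C | intermediate (key-step product)
23 | 4-(tert-butyldimethylsilyloxy)-5-[(3S)-3-hydroxy-6-methylhepta-1,5-dien-2-yl]-3-methoxy-2-methylphenol | C=C(c1cc(O)c(C)c(OC)c1O[Si](C)(C)C(C)(C)C)[C@H](CC=C(C)C)O | intermediate
24 | 4-(tert-butyldimethylsilyloxy)-5-[(3S)-3-hydroxy-6-methylhepta-1,5-dien-2-yl]-3-methoxy-2-methylphenyl acetate | C=C(c1cc(OC(C)=O)c(C)c(OC)c1O[Si](C)(C)C(C)(C)C)[C@H](CC=C(C)C)O | intermediate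
25 | angelic acid, (Z)-2-methylbut-2-enoic acid | C/C=C(/C)C(=O)O | starting material
26 | (Z)-2-methylbut-2-enoic 2,4,6-trichlorobenzoic anhydride | C/C=C(/C)C(=O)OC(=O)c1c(Cl)cc(Cl)cc1Cl | intermediate (not isolated)
27 | (3S)-2-[5-acetoxy-2-(tert-butyldimethylsilyloxy)-3-methoxy-4-methylphenyl]-6-methylhepta-1,5-dien-3-yl (Z)-2-methylbut-2-enoate | C=C(c1cc(OC(C)=O)c(C)c(OC)c1O[Si](C)(C)C(C)(C)C)[C@H](CC=C(C)C)OC(=O)/C(C)=C\C | intermediate
28 | CNP0305991.1, (3S)-2-(5-acetoxy-2-hydroxy-3-methoxy-4-methylphenyl)-6-methylhepta-1,5-dien-3-yl (Z)-2-methylbut-2-enoate | C=C(c1cc(OC(C)=O)c(C)c(OC)c1O)[C@H](CC=C(C)C)OC(=O)/C(C)=C\C | target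

Total step count: 12. Longest linear sequence: 10 steps (step 2, then steps 4 to 12, from 5; the same length from 8 through step 3).

Steps most likely to fail

Step 8. The ketene may be consumed before it closes: the cross-conjugated diene can enter intermolecular cycloadditions at the temperature needed, the bulky silyloxy group may not rotate outward cleanly, or the tertiary silyl ether may be lost on heating. The fallback sets out from 16 and comes back at 24. Compound 17 is made and added to 4 as in step 7, but the alkoxide is quenched cold with aq. NH4Cl, which gives the free 4-hydroxycyclobutenone F1. Free 4-hydroxy-4-alkenylcyclobutenones are the best documented substrates of this ring expansion; heating F1 in dioxane or toluene should give the hydroquinone F2. The two phenols are then distinguished by their surroundings and no longer by origin. One equivalent of Ac2O with Et3N at −20 °C should acetylate the open C5–OH (between Me and H) in preference to the C2–OH, which sits between OMe and the branched side chain and is hydrogen-bonded to the methoxy oxygen; this gives the C5 monoacetate F3. Silylation of the C2 phenol (TBSCl, imidazole, DMF) gives the bis-silyl acetate F4, and aqueous acid without alcohol (TsOH·H2O, THF/H2O) removes the alkyl silyl ether to give 24.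

Step 4. The vinyllithium may deprotonate the doubly activated α-CH2 of 10 instead of acylating it, the amine set free on work-up may add to the enone, and the 2-acyl diene 13 may dimerise by Diels–Alder reaction or lose the position of its β,γ-double bond before it is reduced. The fallback sets out from 7 and comes back at 15; it also replaces step 5. Compound 11 is generated as before and added at −78 °C to 4-methylpent-3-enal F5, freshly made by Dess–Martin oxidation of commercial 4-methylpent-3-en-1-ol. This fast 1,2-addition gives the racemic alcohol F6 and never passes through an acyl diene. Esterification with (S)-O-methylmandelic acid (DCC, DMAP) gives two diastereomeric esters, the mandelate of the (S)-alcohol F7 and the mandelate of the (R)-alcohol F8. These are separated by chromatography and assigned by the usual mandelate shielding model. Methanolysis of F7 (K2CO3, MeOH) gives 15.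

Step 7. Tin–lithium exchange at the hindered dienyl position may stay incomplete, MeLi left over would then add to 4, and a long exchange time gives the γ-silyloxy vinyllithium room for silyl migration or protonation. The fallback sets out from 16 and comes back at 19. Iododestannylation (I2, CH2Cl2, 0 °C) gives the dienyl iodide F9. Iodine–lithium exchange with t-BuLi (2 equiv) in Et2O at −78 °C is fast and irreversible and leaves no alkyllithium that can attack the dione. The resulting 17 is then treated with 4 in THF and with TBSOTf as in step 7 to give 19.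

Further compounds
F1 | step 8 | 4-[(4S)-4-(tert-butyldimethylsilyloxy)-7-methyl-3-methylideneocta-1,6-dien-2-yl]-4-hydroxy-3-methoxy-2-methylcyclobut-2-en-1-one | O=C1C(C)=C(OC)C1(O)C(=C)C(=C)[C@H](CC=C(C)C)O[Si](C)(C)C(C)(C)C
F2 | step 8 | 2-[(3S)-3-(tert-butyldimethylsilyloxy)-6-methylhepta-1,5-dien-2-yl]-6-methoxy-5-methylbenzene-1,4-diol | C=C(c1cc(O)c(C)c(OC)c1O)[C@H](CC=C(C)C)O[Si](C)(C)C(C)(C)C
F3 | step 8 | 5-[(3S)-3-(tert-butyldimethylsilyloxy)-6-methylhepta-1,5-dien-2-yl]-4-hydroxy-3-methoxy-2-methylphenyl acetate | C=C(c1cc(OC(C)=O)c(C)c(OC)c1O)[C@H](CC=C(C)C)O[Si](C)(C)C(C)(C)C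
F4 | step 8 | 4-(tert-butyldimethylsilyloxy)-5-[(3S)-3-(tert-butyldimethylsilyloxy)-6-methylhepta-1,5-dien-2-yl]-3-methoxy-2-methylphenyl acetate | C=C(c1cc(OC(C)=O)c(C)c(OC)c1O[Si](C)(C)C(C)(C)C)[C@H](CC=C(C)C)O[Si](C)(C)C(C)(C)C
F5 | step 4 | 4-methylpent-3-enal | CC(C)=CCC=O
F6 | step 4 | racemic 7-methyl-3-methylidene-2-(trimethylstannyl)octa-1,6-dien-4-ol | C=C([Sn](C)(C)C)C(=C)C(O)CC=C(C)C
F7 | step 4 | (4S)-7-methyl-3-methylidene-2-(trimethylstannyl)octa-1,6-dien-4-yl (S)-2-methoxy-2-phenylacetate | C=C([Sn](C)(C)C)C(=C)[C@H](CC=C(C)C)OC(=O)[C@@H](OC)c1ccccc1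
F8 | step 4 | (4R)-7-methyl-3-methylidene-2-(trimethylstannyl)octa-1,6-dien-4-yl (S)-2-methoxy-2-phenylacetate | C=C([Sn](C)(C)C)C(=C)[C@@H](CC=C(C)C)OC(=O)[C@@H](OC)c1ccccc1
F9 | step 7 | tert-butyl{[(4S)-2-iodo-7-methyl-3-methylideneocta-1,6-dien-4-yl]oxy}dimethylsilane | IC(=C)C(=C)[C@H](CC=C(C)C)O[Si](C)(C)C(C)(C)C
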